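Ring numbering: O1, C2 (guaiacyl carbon), C3 (branch carbon C3a), C4 (carbinol carbon C4a attached), C5. The plan rests on cutting the tetrahydrofuran at O1–C5 and C3–C4: O1–C2–C3–C3a then maps onto a 2-aryl-3-vinyloxirane and C5–C4–C4a, with the catechol ring, onto an aryl vinyl ketone. One palladium(0)-catalysed (3+2) cycloaddition of the two closes the ring, forms both bonds and sets C3 and C4 under the control of C2, whose bond to O1 stays intact. The epoxide is made with C2 fixed by reagent-controlled chloroallylboration; its vinyl-bearing carbon, erased in the key step, is left cis. Ketone reduction, vinyl cleavage to CH2OH and debenzylation complete the route.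

Key step: step 5

Remark: locants in names follow the ring numbering above; palladium-bound species of step 5 and boron or magnesium alkoxides that are only hydrolysed on work-up are described in the text and not numbered; (−)-Ipc2BOMe, (S)-Me-CBS and catecholborane are taken as commercial.

Step 1
Reactants: 1 4-(benzyloxy)-3-methoxybenzaldehyde; 2 allyl chloride
Product: 4 (1R,2R)-1-[4-(benzyloxy)-3-methoxyphenyl]-2-chlorobut-3-en-1-ol (syn chlorohydrin), via (Z)-γ-chloroallyldiisopinocampheylborane 3 (not isolated)
Conditions: (−)-Ipc2BOMe [from (+)-α-pinene], LiN(c-Hex)2, Et2O–THF, −95 °C; BF3·OEt2; then 1, −95 °C; ethanolamine work-up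
Reagents that add atoms: none
Why: Brown-type asymmetric allylboration with a γ-chloroallyl reagent: lithiated allyl chloride is captured by the borinate at its unsubstituted end, BF3 removes methoxide to free the (Z)-γ-chloroallylborane 3, and this adds to 1 through a closed chair transition state in which the isopinocampheyl groups expose the Si face of the aldehyde (the sense in which the parent allyl reagent turns benzaldehyde into (S)-1-phenylbut-3-en-1-ol), so the carbinol carbon, the future C2, becomes (R) and the Z geometry is translated into the syn chlorohydrin.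

Step 2
Reactants: 4 (1R,2R)-1-[4-(benzyloxy)-3-methoxyphenyl]-2-chlorobut-3-en-1-ol
Product: 5 (2R,3S)-2-[4-(benzyloxy)-3-methoxyphenyl]-3-vinyloxirane (cis)
Conditions: NaH, THF, 0 °C → rt; filtration through basic alumina; used at once
Reagents that add atoms: none
Why: Intramolecular Williamson ether synthesis (3-exo-tet): the sodium alkoxide displaces the neighbouring allylic chloride with inversion at that carbon only, so the syn chlorohydrin should give the cis epoxide while the configuration of C2 is untouched, and the acid-labile benzylic epoxide never meets acid.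

Step 3
Reactants: 6 3,4-bis(benzyloxy)benzaldehyde; 7 vinylmagnesium bromide
Product: 8 rac-1-[3,4-bis(benzyloxy)phenyl]prop-2-en-1-ol
Conditions: THF, 0 °C; aq. NH4Cl
Reagents that add atoms: none
Why: Grignard 1,2-addition of the vinyl nucleophile to the aromatic aldehyde; the carbinol centre is formed racemic and is removed again in step 4.

Step 4
Reactants: 8 rac-1-[3,4-bis(benzyloxy)phenyl]prop-2-en-1-ol
Product: 9 1-[3,4-bis(benzyloxy)phenyl]prop-2-en-1-one
Conditions: activated MnO2 (15 equiv), CH2Cl2, rt; filtered, kept cold, used within hours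
Reagents that add atoms: none
Why: Manganese dioxide oxidation, which is selective for this allylic and benzylic alcohol and runs under neutral heterogeneous conditions that spare the benzyl ethers and do not set off polymerisation of the aryl vinyl ketone; no stereocentre is involved.

Step 5
Reactants: 5 (2R,3S)-2-[4-(benzyloxy)-3-methoxyphenyl]-3-vinyloxirane; 9 1-[3,4-bis(benzyloxy)phenyl]prop-2-en-1-one
Product: 10 [3,4-bis(benzyloxy)phenyl][(2S,3S,4S)-2-(4-benzyloxy-3-methoxyphenyl)-3-vinyltetrahydrofuran-4-yl]methanone (all-trans)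
Conditions: Pd2(dba)3·CHCl3 (2.5 mol %), dppe (6 mol %), Bu4NCl (10 mol %), degassed THF, rt → 40 °C; 9 (1.5 equiv)
Reagents that add atoms: none
Why: Proposed new method: Pd(0) ionises the allylic C3–O bond of 5 with release of ring strain to give a zwitterionic π-allylpalladium alkoxide, whose oxygen adds to the β-carbon of enone 9 (oxa-Michael, O1–C5) and whose resulting ketone enolate then attacks the substituted allyl terminus anti to palladium (C3–C4) with return of Pd(0). The closest known reaction type is the palladium-catalysed (3+2) cycloaddition of vinyl epoxides with doubly activated alkenes; not yet shown is its use with a singly activated, β-unsubstituted aryl vinyl ketone combined with relay of configuration from an aryl-bearing C2. The tetrahydrofuran ring is closed by 5-exo attack of the enolate carbon C4 on C3, which should be preferred over seven-membered closure at the CH2 terminus. C2 keeps its configuration because its bond to oxygen takes no part; the C3 configuration of the epoxide is erased by π–σ–π exchange of the allyl faces through the unsubstituted terminus (assisted by chloride), and C3 is then set under the control of C2 in the ring-closing transition state that places vinyl anti to the C2 aryl group; C4 forms with the aroyl group anti to vinyl and, being α to the ketone, can be equilibrated to that arrangement with catalytic DBU if needed. The step needs branched rather than linear alkylation, face exchange faster than ring closure, and oxa-Michael capture faster than hydride shift of the alkoxide; the five-atom tether, the free CH2 terminus, and an excess of the unhindered enone with a chelating diphosphine (no free phosphine to oligomerise it) are the features relied on.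

Step 6
Reactants: 10 [3,4-bis(benzyloxy)phenyl][(2S,3S,4S)-2-(4-benzyloxy-3-methoxyphenyl)-3-vinyltetrahydrofuran-4-yl]methanone
Product: 11 (R)-[3,4-bis(benzyloxy)phenyl][(2S,3S,4S)-2-(4-benzyloxy-3-methoxyphenyl)-3-vinyltetrahydrofuran-4-yl]methanol
Conditions: (S)-Me-CBS (0.3 equiv), catecholborane (1.8 equiv), toluene, −78 → −20 °C; MeOH quench, aq. NaOH wash
Reagents that add atoms: none
Why: Corey–Bakshi–Shibata reduction: the (S)-oxazaborolidine binds the ketone with the aryl group as the large substituent and delivers hydride to the face that makes C4a (R), the sense of acetophenone to (R)-1-phenylethanol; the Felkin–Anh preference of the adjacent C4 centre (C3 as its large group) is expected to reinforce this, and catecholborane is chosen because it does not hydroborate the vinyl group without a catalyst.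

Step 7
Reactants: 11 (R)-[3,4-bis(benzyloxy)phenyl][(2S,3S,4S)-2-(4-benzyloxy-3-methoxyphenyl)-3-vinyltetrahydrofuran-4-yl]methanol
Product: 14 (R)-[3,4-bis(benzyloxy)phenyl][(2S,3R,4S)-2-(4-benzyloxy-3-methoxyphenyl)-3-(hydroxymethyl)tetrahydrofuran-4-yl]methanol, via vicinal diol 12 (not isolated), via aldehyde 13 (not isolated)
Conditions: OsO4 (2 mol %), NaIO4 (4 equiv), 2,6-lutidine (2 equiv), dioxane–H2O 3:1, rt; filtration and quick extraction; then NaBH4, MeOH, 0 °C
Reagents that add atoms: osmium tetroxide, O=[Os](=O)(=O)=O (delivers the oxygen kept in CH2OH); sodium periodate, [Na+].[O-]I(=O)(=O)=O (terminal oxidant that reloads osmium with oxygen)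
Why: Lemieux–Johnson oxidation followed by borohydride reduction: osmium-catalysed dihydroxylation of the only alkene gives diol 12, periodate cleaves it to aldehyde 13 with loss of the terminal carbon as formaldehyde, and immediate reduction gives the primary alcohol; the lutidine buffer and the short life of 13 guard C3, now α to a carbonyl, against epimerisation, and no other centre is touched.

Step 8
Reactants: 14 (R)-[3,4-bis(benzyloxy)phenyl][(2S,3R,4S)-2-(4-benzyloxy-3-methoxyphenyl)-3-(hydroxymethyl)tetrahydrofuran-4-yl]methanol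
Product: 15 4-{(R)-hydroxy[(2S,3R,4S)-3-(hydroxymethyl)-2-(4-hydroxy-3-methoxyphenyl)tetrahydrofuran-4-yl]methyl}benzene-1,2-diol (target)
Conditions: H2 (1 atm), 10 % Pd/C, EtOAc–MeOH 1:1, rt; stopped when debenzylation is complete
Reagents that add atoms: none
Why: Catalytic hydrogenolysis: the three aryl benzyl ethers should cleave much faster than the ring benzylic ether at C2 or the secondary benzylic alcohol at C4a under neutral, acid-free conditions at one atmosphere, so all four stereocentres are retained and the target is released.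

Compound list
1 | 4-(benzyloxy)-3-methoxybenzaldehyde | COc1cc(C=O)ccc1OCc1ccccc1 | starting material
2 | allyl chloride (3-chloroprop-1-ene) | C=CCCl | starting material
3 | (Z)-(3-chloroprop-2-en-1-yl)bis[(1R,2S,3R,5R)-2,6,6-trimethylbicyclo[3.1.1]heptan-3-yl]borane | Cl/C=C\CB([C@@H]1C[C@@H]2C[C@H]([C@H]1C)C2(C)C)[C@@H]1C[C@@H]2C[C@H]([C@H]1C)C2(C)C | intermediate (not isolated)
4 | (1R,2R)-1-[4-(benzyloxy)-3-methoxyphenyl]-2-chlorobut-3-en-1-ol | COc1cc([C@@H](O)[C@H](Cl)C=C)ccc1OCc1ccccc1 | intermediate
5 | (2R,3S)-2-[4-(benzyloxy)-3-methoxyphenyl]-3-vinyloxirane (cis) | COc1cc([C@H]2O[C@H]2C=C)ccc1OCc1ccccc1 | intermediate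
6 | 3,4-bis(benzyloxy)benzaldehyde | O=Cc1ccc(OCc2ccccc2)c(OCc2ccccc2)c1 | starting material
7 | vinylmagnesium bromide | C=C[Mg]Br | starting material
8 | rac-1-[3,4-bis(benzyloxy)phenyl]prop-2-en-1-ol | C=CC(O)c1ccc(OCc2ccccc2)c(OCc2ccccc2)c1 | intermediate
9 | 1-[3,4-bis(benzyloxy)phenyl]prop-2-en-1-one | C=CC(=O)c1ccc(OCc2ccccc2)c(OCc2ccccc2)c1 | intermediate
10 | [3,4-bis(benzyloxy)phenyl][(2S,3S,4S)-2-(4-benzyloxy-3-methoxyphenyl)-3-vinyltetrahydrofuran-4-yl]methanone | COc1cc([C@H]2OC[C@@H](C(=O)c3ccc(OCc4ccccc4)c(OCc4ccccc4)c3)[C@@H]2C=C)ccc1OCc1ccccc1 | intermediate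
11 | (R)-[3,4-bis(benzyloxy)phenyl][(2S,3S,4S)-2-(4-benzyloxy-3-methoxyphenyl)-3-vinyltetrahydrofuran-4-yl]methanol | COc1cc([C@H]2OC[C@@H]([C@@H](O)c3ccc(OCc4ccccc4)c(OCc4ccccc4)c3)[C@@H]2C=C)ccc1OCc1ccccc1 | intermediate
12 | 1-[(2S,3R,4S)-2-(4-benzyloxy-3-methoxyphenyl)-4-{(R)-[3,4-bis(benzyloxy)phenyl](hydroxy)methyl}tetrahydrofuran-3-yl]ethane-1,2-diol, both epimers at the new carbinol | COc1cc([C@H]2OC[C@@H]([C@@H](O)c3ccc(OCc4ccccc4)c(OCc4ccccc4)c3)[C@@H]2C(O)CO)ccc1OCc1ccccc1 | intermediate (not isolated)
13 | (2S,3S,4S)-2-(4-benzyloxy-3-methoxyphenyl)-4-{(R)-[3,4-bis(benzyloxy)phenyl](hydroxy)methyl}tetrahydrofuran-3-carbaldehyde | COc1cc([C@H]2OC[C@@H]([C@@H](O)c3ccc(OCc4ccccc4)c(OCc4ccccc4)c3)[C@@H]2C=O)ccc1OCc1ccccc1 | intermediate (not isolated)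
14 | (R)-[3,4-bis(benzyloxy)phenyl][(2S,3R,4S)-2-(4-benzyloxy-3-methoxyphenyl)-3-(hydroxymethyl)tetrahydrofuran-4-yl]methanol | COc1cc([C@H]2OC[C@@H]([C@@H](O)c3ccc(OCc4ccccc4)c(OCc4ccccc4)c3)[C@@H]2CO)ccc1OCc1ccccc1 | intermediate
15 | 4-{(R)-hydroxy[(2S,3R,4S)-3-(hydroxymethyl)-2-(4-hydroxy-3-methoxyphenyl)tetrahydrofuran-4-yl]methyl}benzene-1,2-diol | COc1cc([C@H]2OC[C@@H]([C@@H](O)c3ccc(O)c(O)c3)[C@@H]2CO)ccc1O | target

Total step count: 8. Longest linear sequence: 6 steps (steps 1, 2, 5, 6, 7, 8).

Steps most likely to fail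

Step 5 (the proposed new method). What may go wrong: the alkoxide of the π-allyl intermediate may undergo hydride shift to an aryl ketone instead of adding to the enone, the enolate may oligomerise the enone, or ring closure may outrun exchange of the allyl faces so that the cis geometry of the epoxide is carried into a 2,3-cis ring. The fallback uses established chemistry, sets out from 5 and returns at 10. Epoxide 5 is combined under the same palladium catalysis with commercial, freshly distilled diethyl methylenemalonate. This is a doubly activated alkene of the class for which the cycloaddition is established, and its stabilised carbanion closes the ring more slowly, which leaves time for the allyl faces to exchange. The expected product is diethyl (2S,3S)-2-(4-benzyloxy-3-methoxyphenyl)-3-vinyltetrahydrofuran-4,4-dicarboxylate F1. Krapcho dealkoxycarbonylation (LiCl, wet DMSO, 140 °C) should give ethyl (2S,3S,4S)-2-(4-benzyloxy-3-methoxyphenyl)-3-vinyltetrahydrofuran-4-carboxylate F2, C4 settling trans to vinyl on protonation. Treatment with MeNH(OMe)·HCl and i-PrMgCl (THF, −20 °C) gives the Weinreb amide (2S,3S,4S)-2-(4-benzyloxy-3-methoxyphenyl)-N-methoxy-N-methyl-3-vinyltetrahydrofuran-4-carboxamide F3. Addition of 3,4-bis(benzyloxy)phenylmagnesium bromide F4 (from commercial 4-bromo-1,2-bis(benzyloxy)benzene and magnesium, THF, 0 °C) then gives ketone 10.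

Step 1. What may go wrong: the lithiated allyl chloride may decompose, or the (Z)-chloroallylborane may isomerise by 1,3-boron shift before it meets the aldehyde, so that facial and syn/anti selectivity are eroded and C2 is no longer uniform. The fallback sets out from 1 and returns at 10. Aldehyde 1 is homologated by Wittig reaction with (triphenylphosphoranylidene)acetaldehyde (toluene, 80 °C) to (E)-3-[4-(benzyloxy)-3-methoxyphenyl]prop-2-enal F5. Iminium-catalysed epoxidation with aqueous H2O2 (CH2Cl2, rt) uses the (S)-diarylprolinol trimethylsilyl ether, the antipode of the catalyst that converts cinnamaldehyde into its (2R,3S)-epoxide. It should give (2S,3R)-3-[4-(benzyloxy)-3-methoxyphenyl]oxirane-2-carbaldehyde F6, the catalyst fixing the aryl-bearing carbon directly in the conjugate-addition step. Wittig methylenation with methylenetriphenylphosphorane F7 (from Ph3PCH3Br and KHMDS, THF, −78 °C) gives (2R,3R)-2-[4-(benzyloxy)-3-methoxyphenyl]-3-vinyloxirane F8. This is the trans isomer of 5 with the same C2; it takes the place of 5 in step 5 and delivers 10.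

Step 6. What may go wrong: poor facial selectivity, because the α-branched ring carbon C4 is nearly as large as the aryl group for the oxazaborolidine and the C4 centre may oppose the catalyst. The fallback sets out from 10 and returns at 11. Ketone 10 is reduced without reagent control (NaBH4, MeOH, −20 °C) and the carbinol epimers are separated, the (R) epimer being 11. The unwanted (S)-[3,4-bis(benzyloxy)phenyl][(2S,3S,4S)-2-(4-benzyloxy-3-methoxyphenyl)-3-vinyltetrahydrofuran-4-yl]methanol F9 is inverted by Mitsunobu reaction with 4-nitrobenzoic acid (PPh3, DIAD, THF, 0 °C). This gives (R)-[3,4-bis(benzyloxy)phenyl][(2S,3S,4S)-2-(4-benzyloxy-3-methoxyphenyl)-3-vinyltetrahydrofuran-4-yl]methyl 4-nitrobenzoate F10, whose methanolysis (K2CO3, MeOH, rt) gives 11.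

Further compounds
F1 | step 5 | diethyl (2S,3S)-2-(4-benzyloxy-3-methoxyphenyl)-3-vinyltetrahydrofuran-4,4-dicarboxylate | COc1cc([C@H]2OCC(C(=O)OCC)(C(=O)OCC)[C@@H]2C=C)ccc1OCc1ccccc1
F2 | step 5 | ethyl (2S,3S,4S)-2-(4-benzyloxy-3-methoxyphenyl)-3-vinyltetrahydrofuran-4-carboxylate | COc1cc([C@H]2OC[C@@H](C(=O)OCC)[C@@H]2C=C)ccc1OCc1ccccc1
F3 | step 5 | (2S,3S,4S)-2-(4-benzyloxy-3-methoxyphenyl)-N-methoxy-N-methyl-3-vinyltetrahydrofuran-4-carboxamide | COc1cc([C@H]2OC[C@@H](C(=O)N(C)OC)[C@@H]2C=C)ccc1OCc1ccccc1
F4 | step 5 | 3,4-bis(benzyloxy)phenylmagnesium bromide | Br[Mg]c1ccc(OCc2ccccc2)c(OCc2ccccc2)c1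
F5 | step 1 | (E)-3-[4-(benzyloxy)-3-methoxyphenyl]prop-2-enal | COc1cc(/C=C/C=O)ccc1OCc1ccccc1
F6 | step 1 | (2S,3R)-3-[4-(benzyloxy)-3-methoxyphenyl]oxirane-2-carbaldehyde (trans) | COc1cc([C@H]2O[C@@H]2C=O)ccc1OCc1ccccc1
F7 | step 1 | methylenetriphenylphosphorane | C=P(c1ccccc1)(c1ccccc1)c1ccccc1
F8 | step 1 | (2R,3R)-2-[4-(benzyloxy)-3-methoxyphenyl]-3-vinyloxirane (trans) | COc1cc([C@H]2O[C@@H]2C=C)ccc1OCc1ccccc1
F9 | step 6 | (S)-[3,4-bis(benzyloxy)phenyl][(2S,3S,4S)-2-(4-benzyloxy-3-methoxyphenyl)-3-vinyltetrahydrofuran-4-yl]methanol | COc1cc([C@H]2OC[C@@H]([C@H](O)c3ccc(OCc4ccccc4)c(OCc4ccccc4)c3)[C@@H]2C=C)ccc1OCc1ccccc1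
F10 | step 6 | (R)-[3,4-bis(benzyloxy)phenyl][(2S,3S,4S)-2-(4-benzyloxy-3-methoxyphenyl)-3-vinyltetrahydrofuran-4-yl]methyl 4-nitrobenzoate | COc1cc([C@H]2OC[C@@H]([C@@H](OC(=O)c3ccc(cc3)[N+](=O)[O-])c3ccc(OCc4ccccc4)c(OCc4ccccc4)c3)[C@@H]2C=C)ccc1OCc1ccccc1
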